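**Retrosynthetic overview**

- The strategy rests on ring A, the benzoic acid ring: aryloxy at C-6, carboxyl at C-1, methoxy at C-2, the (R)-1-methoxy-3-methylbutyl chain at C-3, and hydrogen at C-4 and C-5.
- Ring A is disconnected at C-1–C-2 and C-5–C-6 by a Diels–Alder/aromatization: C-2 to C-5 come from a 2-alkyl-1-methoxy-1-silyloxybutadiene, C-6, C-1 and the carboxyl carbon from an allyl 3-aryloxypropiolate. Ring A is the only ring formed; ring B is bought as an arene.
- The hindered diaryl ether C–O bond is made at an sp carbon (phenoxide plus dichloroacetylene from trichloroethylene), never on the finished arene.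
- The diene comes from an Evans deconjugative syn-aldol of the (S)-crotonyl imide with isovaleraldehyde, which sets the (R)-carbinol centre, followed by O-methylation, auxiliary removal, esterification and dienolate O-silylation.
- The endgame is phenol O-methylation, Pd(0) removal of both allyl groups and acetal hydrolysis.

Key step: step 12

Remark on the chemistry: the silyl ketene acetal diene is used as the mixture of its geometric isomers, because the acetal carbon ends as an arene carbon and both isomers converge on the same product. Ring B is built from 2-methoxy-4-methylphenol, whose single free hydroxyl fixes the site of formylation.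

**Route**

Step 1
Reactants: 1 (S)-4-benzyl-3-[(E)-but-2-enoyl]oxazolidin-2-one; 2 3-methylbutanal (isovaleraldehyde)
Product: 4 (S)-4-benzyl-3-[(2S,3R)-2-ethenyl-3-hydroxy-5-methylhexanoyl]oxazolidin-2-one, via dibutylboron Z-dienolate of the imide 3 (not isolated)
Conditions: Bu2BOTf, Et3N, CH2Cl2, −78 → 0 °C; then 2, −78 → 0 °C; pH 7 buffer, H2O2, MeOH, 0 °C
Reagents that add atoms: none
Why: Evans boron aldol of a crotonyl imide, in which the Z(O)-boron dienolate 3 reacts at its α-carbon through a Zimmerman–Traxler chair with the auxiliary benzyl group shielding one face, should give the deconjugated 2,3-syn adduct with the carbinol carbon (R) and C-2 (S).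

Step 2
Reactants: 4 (S)-4-benzyl-3-[(2S,3R)-2-ethenyl-3-hydroxy-5-methylhexanoyl]oxazolidin-2-one
Product: 5 (S)-4-benzyl-3-[(2S,3R)-2-ethenyl-3-methoxy-5-methylhexanoyl]oxazolidin-2-one
Conditions: Me3OBF4, 1,8-bis(dimethylamino)naphthalene, 4 Å MS, CH2Cl2, 0 °C → rt
Reagents that add atoms: trimethyloxonium tetrafluoroborate, C[O+](C)C.F[B-](F)(F)F
Why: Meerwein-salt O-methylation buffered by a non-nucleophilic amine alkylates the secondary alcohol without forming an alkoxide, so retro-aldol cleavage and epimerization or conjugation at the vinyl-bearing α-carbon are avoided and both stereocentres are untouched.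

Step 3
Reactants: 5 (S)-4-benzyl-3-[(2S,3R)-2-ethenyl-3-methoxy-5-methylhexanoyl]oxazolidin-2-one
Product: 6 (2S,3R)-2-ethenyl-3-methoxy-5-methylhexanoic acid
Conditions: LiOH·H2O, 30% H2O2, THF/H2O 3:1, 0 °C; aq Na2SO3; then 1 M HCl to pH 3
Reagents that add atoms: hydrogen peroxide (as lithium hydroperoxide), OO
Why: Hydroperoxide is nucleophilic but weakly basic and attacks the exocyclic imide carbonyl selectively (Evans LiOOH cleavage), so the auxiliary is released without alkoxide conditions that could trigger β-elimination of the methoxy group, and the carbinol centre is not involved.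

Step 4
Reactants: 6 (2S,3R)-2-ethenyl-3-methoxy-5-methylhexanoic acid
Product: 7 methyl (2S,3R)-2-ethenyl-3-methoxy-5-methylhexanoate
Conditions: TMSCHN2 (hexanes), MeOH/PhMe 1:4, 0 °C → rt
Reagents that add atoms: (trimethylsilyl)diazomethane, C[Si](C)(C)C=[N+]=[N-]
Why: Diazoalkane esterification of the carboxylic acid runs under essentially neutral conditions and leaves the β-methoxy and vinyl groups untouched.

Step 5
Reactants: 7 methyl (2S,3R)-2-ethenyl-3-methoxy-5-methylhexanoate
Product: 9 1-methoxy-2-[(R)-1-methoxy-3-methylbutyl]-1-(trimethylsilyloxy)buta-1,3-diene (mixture of ketene acetal isomers), via lithium dienolate 8 (not isolated)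
Conditions: LDA, THF, −78 °C; TMSCl, −78 → 0 °C; pentane, filtration, used crude
Reagents that add atoms: chlorotrimethylsilane, C[Si](C)(C)Cl
Why: Kinetic deprotonation of the doubly activated (allylic and α-ester) C-2 hydrogen and O-silylation of dienolate 8 is the standard preparation of 1-alkoxy-1-silyloxybutadienes; the C-2 stereocentre is deliberately destroyed, the (R)-carbinol centre is kept, and low temperature with prompt silylation should keep E1cB loss of methoxide from competing.

Step 6
Reactants: 10 2-methoxy-4-methylphenol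
Product: 11 2-hydroxy-3-methoxy-5-methylbenzaldehyde
Conditions: MgCl2, Et3N, (CH2O)n, MeCN, reflux; 1 M HCl work-up
Reagents that add atoms: paraformaldehyde (formaldehyde unit), C=O
Why: Magnesium-phenoxide-directed ortho-formylation (Casnati–Skattebøl reaction) delivers formaldehyde only ortho to the free hydroxyl, and C-6 is the only free ortho position.

Step 7
Reactants: 11 2-hydroxy-3-methoxy-5-methylbenzaldehyde
Product: 12 2,3-dihydroxy-5-methylbenzaldehyde
Conditions: BBr3, CH2Cl2, −78 °C → rt; H2O
Reagents that add atoms: none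
Why: Lewis-acid ether cleavage with BBr3 (bromide attack at the methyl group) removes the only aryl methyl ether, as is standard for o-vanillin-type substrates, and the aldehyde is recovered on aqueous work-up.

Step 8
Reactants: 12 2,3-dihydroxy-5-methylbenzaldehyde
Product: 13 3-(allyloxy)-2-hydroxy-5-methylbenzaldehyde
Conditions: NaH (2.2 equiv), DMSO, rt; allyl bromide (1.0 equiv), rt; dil. HCl
Reagents that add atoms: allyl bromide, C=CCBr
Why: In the dianion of a 2,3-dihydroxybenzaldehyde the 2-phenoxide is delocalized into and chelated with the ortho formyl group, so the more basic 3-phenoxide should be the one allylated by one equivalent of halide (Williamson ether synthesis).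

Step 9
Reactants: 13 3-(allyloxy)-2-hydroxy-5-methylbenzaldehyde
Product: 14 2-(allyloxy)-6-(1,3-dioxolan-2-yl)-4-methylphenol
Conditions: HOCH2CH2OH, p-TsOH (cat.), benzene, reflux (Dean–Stark); Et3N quench
Reagents that add atoms: ethylene glycol, OCCO
Why: Acid-catalysed acetalization with azeotropic removal of water masks the aldehyde against butyllithium and amines in later steps, while the free phenol and the allyl ether are inert at this temperature.

Step 10
Reactants: 14 2-(allyloxy)-6-(1,3-dioxolan-2-yl)-4-methylphenol; 15 trichloroethylene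
Product: 16 2-[3-(allyloxy)-2-{[(E)-1,2-dichloroethenyl]oxy}-5-methylphenyl]-1,3-dioxolane
Conditions: K2CO3, DMF, 70 °C
Reagents that add atoms: none
Why: Base converts trichloroethylene into dichloroacetylene, to which the phenoxide adds in anti fashion to give the (E)-1,2-dichlorovinyl ether (the known entry to aryl ynol ethers), so the diaryl-ether oxygen is bonded to the future C-6 while that carbon is still unhindered.

Step 11
Reactants: 16 2-[3-(allyloxy)-2-{[(E)-1,2-dichloroethenyl]oxy}-5-methylphenyl]-1,3-dioxolane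
Product: 19 allyl 3-[2-(allyloxy)-6-(1,3-dioxolan-2-yl)-4-methylphenoxy]prop-2-ynoate, via chloroethynyl aryl ether 17 (not isolated), via lithium aryloxyacetylide 18 (not isolated)
Conditions: n-BuLi (2.3 equiv), THF, −78 → −40 °C; then cannulated into ClCO2CH2CH=CH2, THF, −78 °C
Reagents that add atoms: allyl chloroformate, C=CCOC(=O)Cl
Why: Deprotonation and β-elimination of the dichlorovinyl ether gives chloroalkyne 17, chlorine–lithium exchange with the second equivalent of n-BuLi gives acetylide 18, and C-acylation by inverse addition to excess chloroformate gives the ynoate, following the established trichloroethylene route to substituted ynol ethers.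

Step 12
Reactants: 9 1-methoxy-2-[(R)-1-methoxy-3-methylbutyl]-1-(trimethylsilyloxy)buta-1,3-diene; 19 allyl 3-[2-(allyloxy)-6-(1,3-dioxolan-2-yl)-4-methylphenoxy]prop-2-ynoate
Product: 22 allyl 6-[2-(allyloxy)-6-(1,3-dioxolan-2-yl)-4-methylphenoxy]-2-hydroxy-3-[(R)-1-methoxy-3-methylbutyl]benzoate, via cyclohexa-1,4-diene cycloadduct 20 (not isolated), via aryl trimethylsilyl ether 21 (not isolated)
Conditions: 9 (2 equiv), PhMe, 80–100 °C (sealed); then TBAF, AcOH, THF, 0 °C
Reagents that add atoms: none
Why: Proposed new method: the electron-rich 1,1-dioxygenated diene 9 and the push–pull ynoate 19 should combine in a thermal, strongly asynchronous normal-demand [4+2] cycloaddition in which the CH2 terminus of 9 (largest HOMO coefficient) bonds to the aryloxy-bearing β-carbon of 19 and the acetal carbon bonds to the ester α-carbon, giving cyclohexa-1,4-diene 20; the closest known reaction type is the Diels–Alder benzannulation of 1-alkoxy-1-silyloxybutadienes with propiolates and acetylenedicarboxylates to give salicylates, whereas a 3-aryloxypropiolate is not an established dienophile. Ring A is closed by intermolecular cycloaddition, the C-1–C-2 and C-5–C-6 bonds forming in one event on the s-cis diene, so no exo/endo cyclization mode applies; in the stepwise limit the allenoate from conjugate addition collapses onto the silyloxy-oxocarbenium carbon to close the same six-membered ring. Cycloadduct 20 should then lose methanol across C-2/C-5 to give aryl silyl ether 21, which fluoride cleaves to the hydrogen-bonded salicylate 22; the aryloxy group sits on an sp2 carbon of 20 and cannot be the group that leaves. No lasting stereocentre is created, since the ketal carbon of 20 is only transiently stereogenic and is erased on aromatization, and the (R)-centre lies outside the reacting π-system. The step needs regioselectivity and [4+2] over [2+2] periselectivity: the first is secured by matched polarity (ester and aryloxy both make the β-carbon the electrophilic terminus), the second is favoured by the 2-alkyl group biasing the diene toward s-cis. Any 2-methoxy arene formed by the alternative loss of trimethylsilanol is compound 23, the product of step 13.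

Step 13
Reactants: 22 allyl 6-[2-(allyloxy)-6-(1,3-dioxolan-2-yl)-4-methylphenoxy]-2-hydroxy-3-[(R)-1-methoxy-3-methylbutyl]benzoate
Product: 23 allyl 6-[2-(allyloxy)-6-(1,3-dioxolan-2-yl)-4-methylphenoxy]-2-methoxy-3-[(R)-1-methoxy-3-methylbutyl]benzoate
Conditions: MeI, Cs2CO3, DMF, rt
Reagents that add atoms: iodomethane, CI
Why: Williamson O-methylation of the hindered, hydrogen-bonded salicylate phenol, the only acidic OH present, under conditions to which the allyl ester, allyl ether and acetal are stable.

Step 14
Reactants: 23 allyl 6-[2-(allyloxy)-6-(1,3-dioxolan-2-yl)-4-methylphenoxy]-2-methoxy-3-[(R)-1-methoxy-3-methylbutyl]benzoate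
Product: 24 6-[2-(1,3-dioxolan-2-yl)-6-hydroxy-4-methylphenoxy]-2-methoxy-3-[(R)-1-methoxy-3-methylbutyl]benzoic acid
Conditions: Pd(PPh3)4 (cat.), morpholine, THF, rt; pH 5 buffer work-up
Reagents that add atoms: none
Why: Tsuji–Trost-type Pd(0) deallylation, in which oxidative addition to both the allyl ester and the allyl aryl ether gives π-allylpalladium that morpholine traps, unmasks the hindered 2,6-disubstituted benzoic acid without hydrolysis while the acetal keeps the aldehyde from condensing with the amine.

Step 15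
Reactants: 24 6-[2-(1,3-dioxolan-2-yl)-6-hydroxy-4-methylphenoxy]-2-methoxy-3-[(R)-1-methoxy-3-methylbutyl]benzoic acid
Product: 25 6-(2-formyl-6-hydroxy-4-methylphenoxy)-2-methoxy-3-[(1R)-1-methoxy-3-methylbutyl]benzoic acid (CNP0328949.1)
Conditions: 1 M HCl, THF, 0 °C → rt
Reagents that add atoms: water, O
Why: Mild aqueous-acid hydrolysis of the electron-rich aryl dioxolane should release the aldehyde much faster than the benzylic methyl ether ionizes, since its arene carries the deactivating carboxyl group, so the (R)-centre should be preserved.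

**Compound list**

1 | (S)-4-benzyl-3-[(E)-but-2-enoyl]oxazolidin-2-one | C/C=C/C(=O)N1[C@@H](Cc2ccccc2)COC1=O | starting material
2 | 3-methylbutanal (isovaleraldehyde) | CC(C)CC=O | starting material
3 | dibutylboron Z-dienolate of imide 1 | C=C/C=C(\OB(CCCC)CCCC)N1[C@@H](Cc2ccccc2)COC1=O | intermediate (not isolated)
4 | (S)-4-benzyl-3-[(2S,3R)-2-ethenyl-3-hydroxy-5-methylhexanoyl]oxazolidin-2-one | C=C[C@@H]([C@H](O)CC(C)C)C(=O)N1[C@@H](Cc2ccccc2)COC1=O | intermediate
5 | (S)-4-benzyl-3-[(2S,3R)-2-ethenyl-3-methoxy-5-methylhexanoyl]oxazolidin-2-one | C=C[C@@H]([C@H](OC)CC(C)C)C(=O)N1[C@@H](Cc2ccccc2)COC1=O | intermediate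
6 | (2S,3R)-2-ethenyl-3-methoxy-5-methylhexanoic acid | C=C[C@@H]([C@H](OC)CC(C)C)C(=O)O | intermediate
7 | methyl (2S,3R)-2-ethenyl-3-methoxy-5-methylhexanoate | C=C[C@@H]([C@H](OC)CC(C)C)C(=O)OC | intermediate
8 | lithium dienolate of ester 7 | C=CC(=C(OC)O[Li])[C@@H](CC(C)C)OC | intermediate (not isolated)
9 | 1-methoxy-2-[(R)-1-methoxy-3-methylbutyl]-1-(trimethylsilyloxy)buta-1,3-diene (either ketene acetal geometry) | C=CC(=C(OC)O[Si](C)(C)C)[C@@H](CC(C)C)OC | intermediate
10 | 2-methoxy-4-methylphenol | COc1cc(C)ccc1O | starting material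
11 | 2-hydroxy-3-methoxy-5-methylbenzaldehyde | COc1cc(C)cc(C=O)c1O | intermediate
12 | 2,3-dihydroxy-5-methylbenzaldehyde | Cc1cc(O)c(O)c(C=O)c1 | intermediate
13 | 3-(allyloxy)-2-hydroxy-5-methylbenzaldehyde | C=CCOc1cc(C)cc(C=O)c1O | intermediate
14 | 2-(allyloxy)-6-(1,3-dioxolan-2-yl)-4-methylphenol | C=CCOc1cc(C)cc(C2OCCO2)c1O | intermediate
15 | trichloroethylene | ClC=C(Cl)Cl | starting material
16 | 2-[3-(allyloxy)-2-{[(E)-1,2-dichloroethenyl]oxy}-5-methylphenyl]-1,3-dioxolane | C=CCOc1cc(C)cc(C2OCCO2)c1O/C(Cl)=C\Cl | intermediate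
17 | 2-[3-(allyloxy)-2-[(chloroethynyl)oxy]-5-methylphenyl]-1,3-dioxolane | C=CCOc1cc(C)cc(C2OCCO2)c1OC#CCl | intermediate (not isolated)
18 | lithium 2-[2-(allyloxy)-6-(1,3-dioxolan-2-yl)-4-methylphenoxy]acetylide | C=CCOc1cc(C)cc(C2OCCO2)c1OC#C[Li] | intermediate (not isolated)
19 | allyl 3-[2-(allyloxy)-6-(1,3-dioxolan-2-yl)-4-methylphenoxy]prop-2-ynoate | C=CCOC(=O)C#COc1c(OCC=C)cc(C)cc1C1OCCO1 | intermediate
20 | allyl 2-[2-(allyloxy)-6-(1,3-dioxolan-2-yl)-4-methylphenoxy]-6-methoxy-5-[(R)-1-methoxy-3-methylbutyl]-6-(trimethylsilyloxy)cyclohexa-1,4-diene-1-carboxylate (both epimers at C-6) | COC1(O[Si](C)(C)C)C([C@@H](CC(C)C)OC)=CCC(Oc2c(OCC=C)cc(C)cc2C3OCCO3)=C1C(=O)OCC=C | intermediate (not isolated)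
21 | allyl 6-[2-(allyloxy)-6-(1,3-dioxolan-2-yl)-4-methylphenoxy]-3-[(R)-1-methoxy-3-methylbutyl]-2-(trimethylsilyloxy)benzoate | C=CCOC(=O)c1c(O[Si](C)(C)C)c([C@@H](CC(C)C)OC)ccc1Oc1c(OCC=C)cc(C)cc1C1OCCO1 | intermediate (not isolated)
22 | allyl 6-[2-(allyloxy)-6-(1,3-dioxolan-2-yl)-4-methylphenoxy]-2-hydroxy-3-[(R)-1-methoxy-3-methylbutyl]benzoate | C=CCOC(=O)c1c(O)c([C@@H](CC(C)C)OC)ccc1Oc1c(OCC=C)cc(C)cc1C1OCCO1 | intermediate
23 | allyl 6-[2-(allyloxy)-6-(1,3-dioxolan-2-yl)-4-methylphenoxy]-2-methoxy-3-[(R)-1-methoxy-3-methylbutyl]benzoate | C=CCOC(=O)c1c(OC)c([C@@H](CC(C)C)OC)ccc1Oc1c(OCC=C)cc(C)cc1C1OCCO1 | intermediate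
24 | 6-[2-(1,3-dioxolan-2-yl)-6-hydroxy-4-methylphenoxy]-2-methoxy-3-[(R)-1-methoxy-3-methylbutyl]benzoic acid | OC(=O)c1c(OC)c([C@@H](CC(C)C)OC)ccc1Oc1c(O)cc(C)cc1C1OCCO1 | intermediate
25 | 6-(2-formyl-6-hydroxy-4-methylphenoxy)-2-methoxy-3-[(1R)-1-methoxy-3-methylbutyl]benzoic acid | COc1c([C@@H](CC(C)C)OC)ccc(Oc2c(O)cc(C)cc2C=O)c1C(=O)O | target

**Step count**

Total steps: 15. Longest linear sequence: 10 steps (steps 6–15, from 2-methoxy-4-methylphenol 10); the diene branch (steps 1–5) joins at step 12.

**Steps most likely to fail**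

1. Step 12 (proposed new method). The aryloxy donor may make the ynoate too weak a dienophile, so that thermal decay of the diene (protodesilylation, loss of the allylic methoxy group) outruns cycloaddition. Alternatively, the first C–C bond may form without ring closure and the intermediate may expel aryloxide. The fallback uses known chemistry and sets out from diene 9 and phenol 14. It keeps the Diels–Alder/aromatization but uses a halo-ynoate, a dienophile class of established behaviour whose regiochemistry is governed by the ester, and makes the diaryl ether afterwards. Propiolic acid is O-allylated (allyl bromide, NaHCO3, DMF) to allyl prop-2-ynoate F1, which is brominated at the alkyne terminus (NBS, cat. AgNO3, acetone) to allyl 3-bromoprop-2-ynoate F2. Cycloaddition of 9 with F2 (PhMe, 60–80 °C) should give, through the bromo cycloadduct F3 and the bromoaryl silyl ether F4 and after the same fluoride work-up, allyl 6-bromo-2-hydroxy-3-[(R)-1-methoxy-3-methylbutyl]benzoate F5. O-Methylation (MeI, Cs2CO3, DMF) gives allyl 6-bromo-2-methoxy-3-[(R)-1-methoxy-3-methylbutyl]benzoate F6. Ullmann-type coupling of F6 with phenol 14 (CuI, picolinic acid, K3PO4, DMSO, 90 °C) then forms the diaryl ether and comes back to the route at 23.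

2. Step 11. Acetylide 18 may add to the ynoate as it forms (conjugate addition at the aryloxy-bearing carbon) or attack the chloroformate twice, so the acylation is outrun by consumption of its own product. The fallback sets out from acetylide 18, generated as in step 11, and replaces acylation by carboxylation. Dry CO2 at −78 °C gives lithium 3-[2-(allyloxy)-6-(1,3-dioxolan-2-yl)-4-methylphenoxy]prop-2-ynoate F7, a carboxylate that is a far poorer acceptor toward 18. Without acidification the solvent is exchanged for DMF and the salt is O-alkylated with allyl bromide (cat. Bu4NI, rt), which comes back to the route at 19.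

3. Step 5. E1cB loss of methoxide from lithium dienolate 8 may compete with O-silylation, and the allylic methoxy group of the ketene acetal may be lost on heating in step 12. The fallback sets out from aldol adduct 4 and carries the carbinol oxygen unmethylated, so that enolization is done on an alkoxide, which is not a leaving group (Fráter–Seebach-type dianion).
   - LiOH/H2O2 cleavage of 4 gives (2S,3R)-2-ethenyl-3-hydroxy-5-methylhexanoic acid F8.
   - TMSCHN2 gives methyl (2S,3R)-2-ethenyl-3-hydroxy-5-methylhexanoate F9.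
   - LDA (2.2 equiv) then TMSCl (2.5 equiv) at −78 °C gives, through the dilithium alkoxide–dienolate F10, 1-methoxy-2-[(R)-3-methyl-1-(trimethylsilyloxy)butyl]-1-(trimethylsilyloxy)buta-1,3-diene F11.
   - Cycloaddition of F11 with 19 as in step 12 should give, through the bis-silylated cycloadduct F12 and the bis(silyl ether) arene F13 and after fluoride work-up, allyl 6-[2-(allyloxy)-6-(1,3-dioxolan-2-yl)-4-methylphenoxy]-2-hydroxy-3-[(R)-1-hydroxy-3-methylbutyl]benzoate F14.
   - Double O-methylation of the phenol and the benzylic alcohol (NaH, MeI, DMF, 0 °C) comes back to the route at 23.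

Further compounds
F1 | step 12 | allyl prop-2-ynoate | C#CC(=O)OCC=C
F2 | step 12 | allyl 3-bromoprop-2-ynoate | BrC#CC(=O)OCC=C
F3 | step 12 | allyl 2-bromo-6-methoxy-5-[(R)-1-methoxy-3-methylbutyl]-6-(trimethylsilyloxy)cyclohexa-1,4-diene-1-carboxylate | COC1(O[Si](C)(C)C)C([C@@H](CC(C)C)OC)=CCC(Br)=C1C(=O)OCC=C
F4 | step 12 | allyl 6-bromo-3-[(R)-1-methoxy-3-methylbutyl]-2-(trimethylsilyloxy)benzoate | C=CCOC(=O)c1c(O[Si](C)(C)C)c([C@@H](CC(C)C)OC)ccc1Br
F5 | step 12 | allyl 6-bromo-2-hydroxy-3-[(R)-1-methoxy-3-methylbutyl]benzoate | C=CCOC(=O)c1c(O)c([C@@H](CC(C)C)OC)ccc1Br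
F6 | step 12 | allyl 6-bromo-2-methoxy-3-[(R)-1-methoxy-3-methylbutyl]benzoate | C=CCOC(=O)c1c(OC)c([C@@H](CC(C)C)OC)ccc1Br
F7 | step 11 | lithium 3-[2-(allyloxy)-6-(1,3-dioxolan-2-yl)-4-methylphenoxy]prop-2-ynoate | [Li+].[O-]C(=O)C#COc1c(OCC=C)cc(C)cc1C1OCCO1
F8 | step 5 | (2S,3R)-2-ethenyl-3-hydroxy-5-methylhexanoic acid | C=C[C@@H]([C@H](O)CC(C)C)C(=O)O
F9 | step 5 | methyl (2S,3R)-2-ethenyl-3-hydroxy-5-methylhexanoate | C=C[C@@H]([C@H](O)CC(C)C)C(=O)OC
F10 | step 5 | dilithium alkoxide–dienolate of ester F9 | C=CC(=C(OC)O[Li])[C@@H](CC(C)C)O[Li]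
F11 | step 5 | 1-methoxy-2-[(R)-3-methyl-1-(trimethylsilyloxy)butyl]-1-(trimethylsilyloxy)buta-1,3-diene | C=CC(=C(OC)O[Si](C)(C)C)[C@@H](CC(C)C)O[Si](C)(C)C
F12 | step 5 | allyl 2-[2-(allyloxy)-6-(1,3-dioxolan-2-yl)-4-methylphenoxy]-6-methoxy-5-[(R)-3-methyl-1-(trimethylsilyloxy)butyl]-6-(trimethylsilyloxy)cyclohexa-1,4-diene-1-carboxylate | COC1(O[Si](C)(C)C)C([C@@H](CC(C)C)O[Si](C)(C)C)=CCC(Oc2c(OCC=C)cc(C)cc2C3OCCO3)=C1C(=O)OCC=C
F13 | step 5 | allyl 6-[2-(allyloxy)-6-(1,3-dioxolan-2-yl)-4-methylphenoxy]-3-[(R)-3-methyl-1-(trimethylsilyloxy)butyl]-2-(trimethylsilyloxy)benzoate | C=CCOC(=O)c1c(O[Si](C)(C)C)c([C@@H](CC(C)C)O[Si](C)(C)C)ccc1Oc1c(OCC=C)cc(C)cc1C1OCCO1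
F14 | step 5 | allyl 6-[2-(allyloxy)-6-(1,3-dioxolan-2-yl)-4-methylphenoxy]-2-hydroxy-3-[(R)-1-hydroxy-3-methylbutyl]benzoate | C=CCOC(=O)c1c(O)c([C@@H](CC(C)C)O)ccc1Oc1c(OCC=C)cc(C)cc1C1OCCO1
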